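**Strategy.** Ring B (C1'–C6') is disconnected at C1'–C6' and C2'–C3'. Its C4'/C5' catechol oxygens are those of a 2,3-bis(silyloxy)butadiene. C1', C2' and the C2' bromine are those of a bromoethynyl ketone whose carbonyl carbon is the future bridge on C6 of ring A. One thermal [4+2] cycloaddition therefore builds ring B with both oxygens and the C2' bromine in place. Dehydrogenation, one bromination at C3', deoxygenation of the bridge and ether cleavage finish the synthesis. The dienophile is a fully substituted ring A aryl ketone (C5 Br, C3/C4 OMe, C1 CH2OMe), made from an aryl iodide and 3-(trimethylsilyl)propynal.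

Key step: step 6

Remark: atoms are numbered as in the target (ring A: C1 CH2OH, C2 H, C3/C4 OH, C5 Br, C6 bridge; ring B: C1' bridge, C2'/C3' Br, C4'/C5' OH, C6' H), and 1, 4 and 9 are taken to be catalogue chemicals.

**Step 1**
Reactants: 1 (3-bromo-4,5-dimethoxyphenyl)methanol
Product: 2 1-bromo-2,3-dimethoxy-5-(methoxymethyl)benzene
Conditions: NaH, MeI, THF, 0 °C→rt
Reagents that add atoms: iodomethane, CI
Why: Williamson ether synthesis on the primary benzylic alkoxide gives a methyl ether that should pass unchanged through the organometallic, oxidative, thermal and acidic steps and that the final BBr3 step converts into the hydroxymethyl group together with the aryl ethers.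

**Step 2**
Reactants: 2 1-bromo-2,3-dimethoxy-5-(methoxymethyl)benzene
Product: 3 3-bromo-2-iodo-4,5-dimethoxy-1-(methoxymethyl)benzene
Conditions: I2, AgOCOCF3, CHCl3, 0 °C→rt, dark
Reagents that add atoms: iodine, II
Why: Electrophilic aromatic iodination by trifluoroacetyl hypoiodite should enter C6, para to the in-plane C3 methoxy group and between C5–Br and the C1 side chain, by analogy with the bromination and benzylation of 3-bromo-4,5-dimethoxybenzyl compounds, which fixes the ring A pattern without directing-group chemistry.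

**Step 3**
Reactants: 3 3-bromo-2-iodo-4,5-dimethoxy-1-(methoxymethyl)benzene; 4 3-(trimethylsilyl)prop-2-ynal
Product: 6 rac-1-[2-bromo-3,4-dimethoxy-6-(methoxymethyl)phenyl]-3-(trimethylsilyl)prop-2-yn-1-ol, via arylmagnesium chloride 5 (not isolated)
Conditions: iPrMgCl·LiCl, THF, −40→−20 °C; then 4, −40→0 °C; aq. NH4Cl
Reagents that add atoms: none
Why: Iodine–magnesium exchange with the turbo-Grignard reagent is far faster at C–I than at C–Br and the ortho-bromoaryl Grignard is stable at low temperature, so Grignard 1,2-addition to the unhindered ynal should give the propargylic alcohol, whose new carbinol stereocentre forms without control as a racemate and is removed in step 4.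

**Step 4**
Reactants: 6 rac-1-[2-bromo-3,4-dimethoxy-6-(methoxymethyl)phenyl]-3-(trimethylsilyl)prop-2-yn-1-ol
Product: 7 1-[2-bromo-3,4-dimethoxy-6-(methoxymethyl)phenyl]-3-(trimethylsilyl)prop-2-yn-1-one
Conditions: Dess–Martin periodinane, CH2Cl2, rt
Reagents that add atoms: none
Why: Dess–Martin oxidation of a secondary benzylic propargylic alcohol to the ynone proceeds under neutral conditions that leave the alkynylsilane, the aryl bromide and the ethers untouched.

**Step 5**
Reactants: 7 1-[2-bromo-3,4-dimethoxy-6-(methoxymethyl)phenyl]-3-(trimethylsilyl)prop-2-yn-1-one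
Product: 8 3-bromo-1-[2-bromo-3,4-dimethoxy-6-(methoxymethyl)phenyl]prop-2-yn-1-one
Conditions: NBS, AgNO3 (10 mol %), acetone, rt, dark
Reagents that add atoms: N-bromosuccinimide, O=C1CCC(=O)N1Br
Why: Silver-catalysed bromodesilylation of an alkynylsilane with NBS, through the silver acetylide, is a standard one-step route to 1-bromoalkynes and places on the dienophile the bromine that becomes C2'–Br, so this bromine never has to be introduced by aromatic substitution beside ring A.

**Step 6**
Reactants: 8 3-bromo-1-[2-bromo-3,4-dimethoxy-6-(methoxymethyl)phenyl]prop-2-yn-1-one; 9 2,3-bis(trimethylsilyloxy)buta-1,3-diene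
Product: 10 [2-bromo-4,5-bis(trimethylsilyloxy)cyclohexa-1,4-dien-1-yl][2-bromo-3,4-dimethoxy-6-(methoxymethyl)phenyl]methanone
Conditions: 9 (2 equiv), PhMe, 80 °C, sealed tube, BHT (trace); excess 9 removed in vacuo, 10 used crude
Reagents that add atoms: none
Why: The electron-rich diene 9 and the bromoalkynyl ketone 8, whose LUMO is lowered by the carbonyl group, should combine in a concerted, thermally allowed [π4s+π2s] Diels–Alder reaction of normal electron demand. The closest known reaction type is the cycloaddition of haloalkynyl ketones, ethynyl ketones and alkynoates with 2-silyloxy- and 2,3-bis(silyloxy)butadienes, which gives cyclohexa-1,4-diene silyl enol ethers that are later dehydrogenated to phenols or catechols. Ring B is closed as a six-membered carbocycle by a two-bond intermolecular annulation, C1'–C6' and C2'–C3' being formed together and suprafacially on both partners, not by cyclisation of an open chain. No stereocentre is formed, because the two new sp3 carbons C3' and C6' are CH2 groups. The step needs only chemoselectivity: 9 is symmetric, so no regioisomers can arise, the ynone triple bond is the sole dienophile, and the tetrasubstituted, bromine-bearing C1'=C2' bond of 10 should not add a second diene. The two ortho substituents of ring A turn the aryl ring out of the carbonyl plane but leave the C≡C–C=O unit conjugated and its bromine-bearing terminus open to the diene.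

**Step 7**
Reactants: 10 [2-bromo-4,5-bis(trimethylsilyloxy)cyclohexa-1,4-dien-1-yl][2-bromo-3,4-dimethoxy-6-(methoxymethyl)phenyl]methanone
Product: 12 (2-bromo-4,5-dihydroxyphenyl)[2-bromo-3,4-dimethoxy-6-(methoxymethyl)phenyl]methanone, via bis(trimethylsilyl) aryl ether 11 (not isolated)
Conditions: DDQ (1.05 equiv), PhMe, 0 °C→rt; then 1 M HCl, THF, rt
Reagents that add atoms: none
Why: Dehydrogenation with DDQ (hydride abstraction from the doubly allylic C3'/C6' methylene, then loss of a proton) is driven by aromatisation of ring B, and dilute acid then hydrolyses the labile aryl trimethylsilyl ethers without touching the methyl ethers.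

**Step 8**
Reactants: 12 (2-bromo-4,5-dihydroxyphenyl)[2-bromo-3,4-dimethoxy-6-(methoxymethyl)phenyl]methanone
Product: 13 [2-bromo-3,4-dimethoxy-6-(methoxymethyl)phenyl](2,3-dibromo-4,5-dihydroxyphenyl)methanone
Conditions: Br2 (1.0 equiv), NaOAc, AcOH, rt
Reagents that add atoms: bromine, BrBr
Why: Electrophilic aromatic bromination of an acylcatechol is expected ortho to the hydroxyl that is para to the carbonyl and meta to the acyl group, by analogy with the 5-bromination of protocatechuic aldehyde and esters, which here is C3' (also ortho to C2'–Br), while ring A, which has no free phenol, should not react with one equivalent at room temperature.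

**Step 9**
Reactants: 13 [2-bromo-3,4-dimethoxy-6-(methoxymethyl)phenyl](2,3-dibromo-4,5-dihydroxyphenyl)methanone
Product: 14 rac-[2-bromo-3,4-dimethoxy-6-(methoxymethyl)phenyl](2,3-dibromo-4,5-dihydroxyphenyl)methanol
Conditions: NaBH4 (excess), THF–MeOH, 0 °C→rt
Reagents that add atoms: none
Why: Borohydride reduction of a diaryl ketone gives the benzhydrol as a racemate whose stereocentre disappears in step 10, with aryl bromides and ethers inert to the reagent.

**Step 10**
Reactants: 14 rac-[2-bromo-3,4-dimethoxy-6-(methoxymethyl)phenyl](2,3-dibromo-4,5-dihydroxyphenyl)methanol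
Product: 15 3,4-dibromo-5-{[2-bromo-3,4-dimethoxy-6-(methoxymethyl)phenyl]methyl}benzene-1,2-diol
Conditions: Et3SiH, CF3CO2H, CH2Cl2, 0 °C→rt
Reagents that add atoms: none
Why: Ionic hydrogenation, in which CF3CO2H ionises the benzhydrol to a cation stabilised by the para C4' hydroxyl and Et3SiH delivers hydride, should be much faster than ionisation of the primary benzylic methyl ether on the bromine-deactivated ring A.

**Step 11**
Reactants: 15 3,4-dibromo-5-{[2-bromo-3,4-dimethoxy-6-(methoxymethyl)phenyl]methyl}benzene-1,2-diol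
Product: 17 3-bromo-4-[(2,3-dibromo-4,5-dihydroxyphenyl)methyl]-5-(hydroxymethyl)benzene-1,2-diol, via benzylic bromide 16 (not isolated)
Conditions: BBr3 (excess), CH2Cl2, −78 °C→rt; then H2O–acetone, NaHCO3, rt, under argon
Reagents that add atoms: water, O
Why: Lewis-acid ether cleavage with BBr3 demethylates both aryl ethers and turns the benzylic methyl ether into the benzylic bromide, a para-hydroxybenzyl bromide (OH at C4) that buffered water should hydrolyse by an SN1 path through the quinone methide to the hydroxymethyl group.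

**Compound list**
1 | (3-bromo-4,5-dimethoxyphenyl)methanol | OCc1cc(Br)c(OC)c(OC)c1 | starting material
2 | 1-bromo-2,3-dimethoxy-5-(methoxymethyl)benzene | COCc1cc(Br)c(OC)c(OC)c1 | intermediate
3 | 3-bromo-2-iodo-4,5-dimethoxy-1-(methoxymethyl)benzene | COCc1cc(OC)c(OC)c(Br)c1I | intermediate
4 | 3-(trimethylsilyl)prop-2-ynal | C[Si](C)(C)C#CC=O | starting material
5 | [2-bromo-3,4-dimethoxy-6-(methoxymethyl)phenyl]magnesium chloride (LiCl complex) | COCc1cc(OC)c(OC)c(Br)c1[Mg]Cl | intermediate (not isolated)
6 | rac-1-[2-bromo-3,4-dimethoxy-6-(methoxymethyl)phenyl]-3-(trimethylsilyl)prop-2-yn-1-ol (racemate) | COCc1cc(OC)c(OC)c(Br)c1C(O)C#C[Si](C)(C)C | intermediate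
7 | 1-[2-bromo-3,4-dimethoxy-6-(methoxymethyl)phenyl]-3-(trimethylsilyl)prop-2-yn-1-one | COCc1cc(OC)c(OC)c(Br)c1C(=O)C#C[Si](C)(C)C | intermediate
8 | 3-bromo-1-[2-bromo-3,4-dimethoxy-6-(methoxymethyl)phenyl]prop-2-yn-1-one | COCc1cc(OC)c(OC)c(Br)c1C(=O)C#CBr | intermediate
9 | 2,3-bis(trimethylsilyloxy)buta-1,3-diene | C=C(O[Si](C)(C)C)C(=C)O[Si](C)(C)C | starting material
10 | [2-bromo-4,5-bis(trimethylsilyloxy)cyclohexa-1,4-dien-1-yl][2-bromo-3,4-dimethoxy-6-(methoxymethyl)phenyl]methanone | COCc1cc(OC)c(OC)c(Br)c1C(=O)C1=C(Br)CC(O[Si](C)(C)C)=C(O[Si](C)(C)C)C1 | intermediate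
11 | [2-bromo-4,5-bis(trimethylsilyloxy)phenyl][2-bromo-3,4-dimethoxy-6-(methoxymethyl)phenyl]methanone | COCc1cc(OC)c(OC)c(Br)c1C(=O)c1cc(O[Si](C)(C)C)c(O[Si](C)(C)C)cc1Br | intermediate (not isolated)
12 | (2-bromo-4,5-dihydroxyphenyl)[2-bromo-3,4-dimethoxy-6-(methoxymethyl)phenyl]methanone | COCc1cc(OC)c(OC)c(Br)c1C(=O)c1cc(O)c(O)cc1Br | intermediate
13 | [2-bromo-3,4-dimethoxy-6-(methoxymethyl)phenyl](2,3-dibromo-4,5-dihydroxyphenyl)methanone | COCc1cc(OC)c(OC)c(Br)c1C(=O)c1cc(O)c(O)c(Br)c1Br | intermediate
14 | rac-[2-bromo-3,4-dimethoxy-6-(methoxymethyl)phenyl](2,3-dibromo-4,5-dihydroxyphenyl)methanol (racemate) | COCc1cc(OC)c(OC)c(Br)c1C(O)c1cc(O)c(O)c(Br)c1Br | intermediate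
15 | 3,4-dibromo-5-{[2-bromo-3,4-dimethoxy-6-(methoxymethyl)phenyl]methyl}benzene-1,2-diol | COCc1cc(OC)c(OC)c(Br)c1Cc1cc(O)c(O)c(Br)c1Br | intermediate
16 | 3-bromo-5-(bromomethyl)-4-[(2,3-dibromo-4,5-dihydroxyphenyl)methyl]benzene-1,2-diol | BrCc1cc(O)c(O)c(Br)c1Cc1cc(O)c(O)c(Br)c1Br | intermediate (not isolated)
17 | 3-bromo-4-[(2,3-dibromo-4,5-dihydroxyphenyl)methyl]-5-(hydroxymethyl)benzene-1,2-diol (achiral) | OCc1cc(O)c(O)c(Br)c1Cc1cc(O)c(O)c(Br)c1Br | target

**Step count.** Total: 11 steps. Longest linear sequence: 11 steps (1 to 17); 4 and 9 enter as purchased.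

**Steps most likely to fail**

Step 6. The bromoalkyne may be consumed by bromine transfer to the silyl enol ether carbons of the diene, or by oligomerisation, faster than it undergoes cycloaddition. The fallback moves the C2' bromine to the end of the sequence and sets out from 7. Protodesilylation (Na2B4O7 cat., MeOH–H2O, rt) should give the terminal ynone 1-[2-bromo-3,4-dimethoxy-6-(methoxymethyl)phenyl]prop-2-yn-1-one F1. Its Diels–Alder reaction with 9 (PhMe, 80 °C) should give the cycloadduct [4,5-bis(trimethylsilyloxy)cyclohexa-1,4-dien-1-yl][2-bromo-3,4-dimethoxy-6-(methoxymethyl)phenyl]methanone F2. DDQ should convert this into the bis(silyl) ether [3,4-bis(trimethylsilyloxy)phenyl][2-bromo-3,4-dimethoxy-6-(methoxymethyl)phenyl]methanone F3, which dilute HCl hydrolyses to the catechol ketone [2-bromo-3,4-dimethoxy-6-(methoxymethyl)phenyl](3,4-dihydroxyphenyl)methanone F4. Two equivalents of Br2 in NaOAc/AcOH (Fe powder if the second substitution is slow) should brominate first at C3', giving the monobromide (3-bromo-4,5-dihydroxyphenyl)[2-bromo-3,4-dimethoxy-6-(methoxymethyl)phenyl]methanone F5, and then at C2', para to the C5' hydroxyl, as in the 5,6-dibromination of vanillin-type carbonyl compounds. The route is rejoined at 13.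

Step 8. Bromine may attack C6', ortho to the C5' hydroxyl, or the catechol may be oxidised to the ortho-quinone in place of clean substitution at C3'. The fallback sets out from 12 and differentiates the two oxygens first. The dianion (NaH, 2.2 equiv, DMSO) with one equivalent of MeI should alkylate the more nucleophilic, non-conjugated C5' phenoxide and give the monomethyl ether (2-bromo-4-hydroxy-5-methoxyphenyl)[2-bromo-3,4-dimethoxy-6-(methoxymethyl)phenyl]methanone F6. With only the C4' hydroxyl free, Br2/NaOAc/AcOH can substitute only ortho to it, at C3', giving [2-bromo-3,4-dimethoxy-6-(methoxymethyl)phenyl](2,3-dibromo-4-hydroxy-5-methoxyphenyl)methanone F7. NaBH4 should then give the benzhydrol rac-[2-bromo-3,4-dimethoxy-6-(methoxymethyl)phenyl](2,3-dibromo-4-hydroxy-5-methoxyphenyl)methanol F8, and Et3SiH/CF3CO2H the diarylmethane 2,3-dibromo-4-{[2-bromo-3,4-dimethoxy-6-(methoxymethyl)phenyl]methyl}-6-methoxyphenol F9. BBr3 removes the extra methyl group with the others, so the route is rejoined at 16 and ends at 17 as in step 11.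

Step 9. Hydride addition may be slow or incomplete, because the carbonyl is screened by three ortho substituents and, once the basic medium deprotonates the C4' phenol, becomes a vinylogous carboxylate. The fallback replaces nucleophilic reduction by acid-activated ionic hydrogenation and sets out from 13. Et3SiH with CF3SO3H in CF3CO2H/CH2Cl2 protonates the carbonyl oxygen while the phenol stays neutral and acts as a donor. The silane should then reduce the ketone to 14, which ionises and is reduced again in the same flask, so the route is rejoined at 15. This fallback makes no new compound (F0).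

**Further compounds**
F1 | step 6 | 1-[2-bromo-3,4-dimethoxy-6-(methoxymethyl)phenyl]prop-2-yn-1-one | COCc1cc(OC)c(OC)c(Br)c1C(=O)C#C
F2 | step 6 | [4,5-bis(trimethylsilyloxy)cyclohexa-1,4-dien-1-yl][2-bromo-3,4-dimethoxy-6-(methoxymethyl)phenyl]methanone | COCc1cc(OC)c(OC)c(Br)c1C(=O)C1=CCC(O[Si](C)(C)C)=C(O[Si](C)(C)C)C1
F3 | step 6 | [3,4-bis(trimethylsilyloxy)phenyl][2-bromo-3,4-dimethoxy-6-(methoxymethyl)phenyl]methanone | COCc1cc(OC)c(OC)c(Br)c1C(=O)c1ccc(O[Si](C)(C)C)c(O[Si](C)(C)C)c1
F4 | step 6 | [2-bromo-3,4-dimethoxy-6-(methoxymethyl)phenyl](3,4-dihydroxyphenyl)methanone | COCc1cc(OC)c(OC)c(Br)c1C(=O)c1ccc(O)c(O)c1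
F5 | step 6 | (3-bromo-4,5-dihydroxyphenyl)[2-bromo-3,4-dimethoxy-6-(methoxymethyl)phenyl]methanone | COCc1cc(OC)c(OC)c(Br)c1C(=O)c1cc(O)c(O)c(Br)c1
F6 | step 8 | (2-bromo-4-hydroxy-5-methoxyphenyl)[2-bromo-3,4-dimethoxy-6-(methoxymethyl)phenyl]methanone | COCc1cc(OC)c(OC)c(Br)c1C(=O)c1cc(OC)c(O)cc1Br
F7 | step 8 | [2-bromo-3,4-dimethoxy-6-(methoxymethyl)phenyl](2,3-dibromo-4-hydroxy-5-methoxyphenyl)methanone | COCc1cc(OC)c(OC)c(Br)c1C(=O)c1cc(OC)c(O)c(Br)c1Br
F8 | step 8 | rac-[2-bromo-3,4-dimethoxy-6-(methoxymethyl)phenyl](2,3-dibromo-4-hydroxy-5-methoxyphenyl)methanol (racemate) | COCc1cc(OC)c(OC)c(Br)c1C(O)c1cc(OC)c(O)c(Br)c1Br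
F9 | step 8 | 2,3-dibromo-4-{[2-bromo-3,4-dimethoxy-6-(methoxymethyl)phenyl]methyl}-6-methoxyphenol | COCc1cc(OC)c(OC)c(Br)c1Cc1cc(OC)c(O)c(Br)c1Br
F0 | step 9 | none | none
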